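## The problem

The target, (2S)-5,7-dihydroxy-2-[4-hydroxy-3-methoxy-5-(3-methylbut-2-en-1-yl)phenyl]chroman-4-one (21), is a flavanone. A phloroglucinol ring A is fused through C4a and C8a to a dihydropyranone ring C, which carries the tetrasubstituted aryl ring B at C2. C2 is the only stereocentre, so nothing in the molecule can relay chirality to it and its S configuration must come from a reagent or catalyst. It is also fragile: it is benzylic and lies β to the C4 ketone through O1, so base opens ring C by retro-oxa-Michael reaction to the achiral chalcone, and strong acid can ionize C2–O1. The prenyl group of ring B sits ortho to the 4'-phenol. Acid closes this pair to a chroman, hydrogenation saturates the olefin, and electrophilic oxidants attack both the olefin and the electron-rich phenol. The prenyl group also has to be placed at C5' and nowhere else. The enabling feature is the vinylogous ester O1–C8a=C4a–C4(=O)–C3. If ring A is written in a keto form with C5 as ketone and C7 as a carbinol, ring C becomes an ordinary 2,3-dihydro-4H-pyran-4-one, the adduct of an aryl aldehyde and a 1-methoxy-3-silyloxy diene spanning C3, C4, C4a and C8a. Oxidation of C7 afterwards gives a 1,3,5-trione, which exists as the phenol.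

## Retrosynthesis

21 from 20. Only the Si–O bond at the 4'-oxygen is cut. The ring B phenol has to stay masked through the acid of the key step and the oxidant of the aromatization. A triisopropylsilyl ether is chosen because buffered fluoride removes it without the acid that endangers the prenyl group or the base that endangers C2.

20 from 18 (through 19) and 18 from 17. No skeletal bond is cut; aromatic ring A is traced back to its hydro form with a C7 carbinol. This is what lets ring A act as a plain vinylogous ester in the key step. The forward direction asks for selective cleavage of the alkyl silyl ether of 17 beside the aryl silyl ether, then an oxidation to trione 19 that spares the prenyl olefin. Tautomerization to 20 erases the C7 centre, so its configuration never matters.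

17 from 7 and 15 (through 16). C2–C3 and O1–C8a are cut. The neighbouring cut at O1–C2 (oxa-Michael closure of a chalcone) runs through the very equilibrium that racemizes flavanones. The cut at C4–C4a (acylation of ring A) would need the stereocentre to be made separately. The chosen cut forms the stereocentre and ring C in one operation from an aldehyde and an enol silane, both much simpler than 17. The forward reaction must give facial control at the aldehyde and a ring closure that does not touch the new C–O bond.

15 from 14, 13, 11, 9 and 8 (through 12 and 10). The enol silane 15 comes from methyl ketone 14 by kinetic enolization. 14 is the ring enol methyl ether of triketone 13, which is the C-acetyl derivative of the symmetric dione 11. 11 is the silyl ether of 5-hydroxycyclohexane-1,3-dione (9), the half-reduced form of phloroglucinol (8). The symmetry of 11 and 13 removes all regiochemical questions in acylation and O-methylation.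

7 from 6, 4, 3, 1 and 2 (through 5). The prenyl group is traced to an aromatic Claisen rearrangement of the 1,1-dimethylallyl ether 4. The only free ortho position of the vanillin core is C5, so the regiochemistry is fixed. 4 comes from propargyl ether 3 by semihydrogenation, and 3 from vanillin (1) and 3-chloro-3-methylbut-1-yne (2).

## Roads not taken

Alternative 1: Ring A is brought in as an aryne. CsF converts the silyl triflate A3 into its aryne, which inserts into the acyl–hydroxyl bond of the (R)-β-silyloxy acid A2. C8a–O and C4a–C4 form together and give the open-chain ortho-hydroxyaryl ketone A1.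
- Merits: ring A arrives aromatic, so no redox detour is needed. The alkoxy group next to the triple bond steers the insertion to the right regioisomer. The stereocentre of A2 can be made by very dependable asymmetric aldol or reduction chemistry. In these respects it is better than the chosen plan.
- Weak points: the fluoride that makes the aryne also attacks the benzylic silyl ether, and A1 is a β-silyloxy ketone that eliminates readily to the chalcone. Ring C then has to be closed in a separate, invertive substitution at an electron-rich benzylic carbinol, where ionization erodes the configuration. Three methoxymethyl acetals must finally be removed with acid beside a prenyl group ortho to a phenol. A3 itself needs several steps.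
- Against this the chosen plan sets a ring closure that retains the C2–O bond, no acetal hydrolysis, and fluoride only in the last, buffered step.

Alternative 2: PdCl2(PPh3)2 (a divalent palladium precatalyst), CO and Et2NH join iodophenol A5, carbon monoxide and aryl acetylene A6. C4a–C4, C4–C3 and O1–C2 form and ring C closes as flavone A4.
- Merits: it is the most convergent route to the whole skeleton, and A4 is achiral and robust. Its key step is more secure than the one chosen here.
- Weak points: the only stereocentre is postponed to an enantioselective reduction of the C2–C3 double bond of A4. This is a poorly electrophilic vinylogous ester, and the reduction must spare the prenyl olefin and the C4 ketone. This is the least secure kind of step for this substrate. Aurone formation competes in the annulation, mono-iodination to A5 must be selective, and the acetals again need acid at the end.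
- The chosen plan is longer on ring A but sets C2 while the skeleton is built, with a catalyst class known to control additions to aryl aldehydes.

Alternative 3: A chiral Brønsted acid (Me2AlCl for racemic material) ionizes the acetal C2–O bond of the 4-methylene-1,3-benzodioxine A8, and the enol carbon recloses on C2. C2–C3 and ring C form and give the tris(silyl) flavanone A7.
- Merits: ring A is aromatic throughout and the sequence is the shortest of all (acetal formation with an aldehyde of the type of 7, methylenation, rearrangement, desilylation). For racemic material it would be preferred to the chosen plan.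
- Weak points: ionization destroys the acetal stereocentre, so the configuration of C2 rests only on ion pairing between a chiral anion and a strongly stabilized para-silyloxybenzyl oxocarbenium ion. That pairing is loose, and useful selectivity is doubtful. Methylenation of a hindered, electron-rich benzodioxinone and handling of the acid-labile enol acetal A8 add risk.
- The chosen plan pays for its redox detour with enantiocontrol that rests on a tightly bound aldehyde–Lewis acid complex.

Key step: step 10

Assumption: (S)-BINOL–Ti(OiPr)4 is taken to direct the enol silane to the Si face of aldehyde 7, the sense this catalyst family shows with aryl aldehydes; (R)-BINOL would be used in the same procedure if the opposite sense were found.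

## Route

Step 1
Reactants: 1 vanillin; 2 3-chloro-3-methylbut-1-yne
Product: 3 3-methoxy-4-[(2-methylbut-3-yn-2-yl)oxy]benzaldehyde
Conditions: DBU, CuCl2·2H2O (cat.), MeCN, 0 °C
Reagents that add atoms: none
Why: Copper-catalysed O-propargylation of a phenol with a tertiary propargylic chloride is the standard entry to aryl 1,1-dimethylpropargyl ethers and tolerates the aldehyde.

Step 2
Reactants: 3 3-methoxy-4-[(2-methylbut-3-yn-2-yl)oxy]benzaldehyde
Product: 4 3-methoxy-4-[(2-methylbut-3-en-2-yl)oxy]benzaldehyde
Conditions: H2 (1 atm), Pd/CaCO3 poisoned with Pb(OAc)2, quinoline, EtOAc, rt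
Reagents that add atoms: none
Why: Semihydrogenation of a terminal alkyne over poisoned palladium stops at the alkene; the aryl aldehyde and the aryl ether are not reduced under these conditions.

Step 3
Reactants: 4 3-methoxy-4-[(2-methylbut-3-en-2-yl)oxy]benzaldehyde
Product: 6 4-hydroxy-3-methoxy-5-(3-methylbut-2-en-1-yl)benzaldehyde, via ortho-dienone 5 (not isolated)
Conditions: PhNEt2, 130 °C
Reagents that add atoms: none
Why: Aromatic Claisen rearrangement; the [3,3] shift can reach only C5 because the other ortho carbon bears the methoxy group, it converts the 1,1-dimethylallyl group into the linear prenyl group, and dienone 5 tautomerizes to the phenol, while the amine solvent suppresses acid-induced loss of isoprene and chroman formation.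

Step 4
Reactants: 6 4-hydroxy-3-methoxy-5-(3-methylbut-2-en-1-yl)benzaldehyde
Product: 7 3-methoxy-5-(3-methylbut-2-en-1-yl)-4-[(triisopropylsilyl)oxy]benzaldehyde
Conditions: TIPSCl, imidazole, DMF, rt
Reagents that add atoms: triisopropylsilyl chloride, CC(C)[Si](Cl)(C(C)C)C(C)C
Why: Silylation of an acidic phenol; the bulky silyl ether between two ortho substituents is meant to outlast the acid of steps 10 and 11 and the oxidant of step 12 and still fall to fluoride.

Step 5
Reactants: 8 phloroglucinol
Product: 9 5-hydroxycyclohexane-1,3-dione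
Conditions: NaBH4, H2O, 0 °C to rt; then acidic ion-exchange resin to pH 4
Reagents that add atoms: none
Why: Hydride reduction of the keto tautomer of the phloroglucinolate; after one carbonyl is reduced the product is a vinylogous carboxylate anion that resists further hydride, as in the half-reduction of resorcinol to cyclohexane-1,3-dione.

Step 6
Reactants: 9 5-hydroxycyclohexane-1,3-dione
Product: 11 5-[(tert-butyldimethylsilyl)oxy]cyclohexane-1,3-dione, via bis-silyl enol ether 10 (not isolated)
Conditions: TBSCl (2.3 equiv), imidazole, DMF, 0 °C to rt; then aq. citric acid, THF, rt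
Reagents that add atoms: tert-butyldimethylsilyl chloride, CC(C)(C)[Si](C)(C)Cl
Why: Silyl chloride and imidazole silylate both the carbinol and the acidic enol; the vinylogous silyl ester of 10 hydrolyses on mild aqueous acid work-up while the secondary alkyl silyl ether stays.

Step 7
Reactants: 11 5-[(tert-butyldimethylsilyl)oxy]cyclohexane-1,3-dione
Product: 13 2-acetyl-5-[(tert-butyldimethylsilyl)oxy]cyclohexane-1,3-dione (enol form), via enol acetate 12 (not isolated)
Conditions: AcOH, DCC, DMAP, CH2Cl2, rt
Reagents that add atoms: acetic acid, CC(=O)O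
Why: Carbodiimide O-acylation of the enol followed by DMAP-mediated O-to-C acyl migration is the standard route to 2-acylcyclohexane-1,3-diones; the symmetric dione offers a single C2.

Step 8
Reactants: 13 2-acetyl-5-[(tert-butyldimethylsilyl)oxy]cyclohexane-1,3-dione
Product: 14 2-acetyl-5-[(tert-butyldimethylsilyl)oxy]-3-methoxycyclohex-2-en-1-one (racemic)
Conditions: TMSCHN2 (hexanes), MeOH–toluene, 0 °C
Reagents that add atoms: (trimethylsilyl)diazomethane, C[Si](C)(C)C=[N+]=[N-]
Why: O-Methylation of the strongly acidic β-triketone by a diazoalkane, which for 2-acylcyclohexane-1,3-diones takes place at the ring enol oxygen; the two ring carbonyls of 13 are equivalent, so one constitutional isomer results.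

Step 9
Reactants: 14 2-acetyl-5-[(tert-butyldimethylsilyl)oxy]-3-methoxycyclohex-2-en-1-one
Product: 15 5-[(tert-butyldimethylsilyl)oxy]-3-methoxy-2-[1-(trimethylsilyloxy)ethenyl]cyclohex-2-en-1-one (racemic)
Conditions: LiN(iPr)2, TMSCl (in situ), THF, −78 °C
Reagents that add atoms: trimethylsilyl chloride, C[Si](C)(C)Cl
Why: Kinetic enolization of a methyl ketone with in situ silyl trapping; the acetyl group is twisted out of conjugation by its two flanking substituents, so its methyl protons are the most accessible, and trapping at −78 °C precedes equilibration to ring enolates that could expel the C5 silyloxy group.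

Step 10
Reactants: 7 3-methoxy-5-(3-methylbut-2-en-1-yl)-4-[(triisopropylsilyl)oxy]benzaldehyde; 15 5-[(tert-butyldimethylsilyl)oxy]-3-methoxy-2-[1-(trimethylsilyloxy)ethenyl]cyclohex-2-en-1-one
Product: 17 (2S)-7-[(tert-butyldimethylsilyl)oxy]-2-{3-methoxy-5-(3-methylbut-2-en-1-yl)-4-[(triisopropylsilyl)oxy]phenyl}-2,3,7,8-tetrahydro-4H-chromene-4,5(6H)-dione (both C7 epimers), via silylated aldol adduct 16 (not isolated)
Conditions: (S)-BINOL (40 mol %), Ti(OiPr)4 (20 mol %), 4 Å MS, Et2O, −20 °C to 0 °C; then TFA, CH2Cl2, 0 °C
Reagents that add atoms: none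
Why: The titanium BINOLate (tetravalent titanium) binds the aldehyde oxygen of 7, and the terminal CH2 of enol silane 15 adds to the carbonyl carbon in a Mukaiyama aldol step with silyl transfer, giving 16 and the C2–C3 bond. Trifluoroacetic acid then removes the trimethylsilyl group, the C2 hydroxyl adds to C8a of the doubly activated β-methoxy enone, and methanol is expelled, which forms O1–C8a. The closest known reaction type is the BINOL–titanium-catalysed formal hetero-Diels–Alder reaction of aryl aldehydes with 1-methoxy-3-silyloxy dienes to 2-aryl-2,3-dihydropyran-4-ones. Ring C closes by a 6-endo-trig addition–elimination at a vinylogous ester carbon. The new stereocentre C2 is set in the aldol step by the catalyst, with (S)-BINOL expected to expose the Si face of the bound aldehyde; the C2–O bond is not broken in the ring closure, so the configuration is retained. The step needs attack at the aldehyde only, which is secured because the ring carbonyl of 15 is an unreactive vinylogous ester, and the enol silane has a single nucleophilic carbon. The racemic C7 centre gives two epimers of 17 that merge in step 12. The 4'-oxygen is silylated so that acid cannot close a chroman onto the prenyl group, and the acid stage is kept short and cold to avoid ionization of C2–O1.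

Step 11
Reactants: 17 (2S)-7-[(tert-butyldimethylsilyl)oxy]-2-{3-methoxy-5-(3-methylbut-2-en-1-yl)-4-[(triisopropylsilyl)oxy]phenyl}-2,3,7,8-tetrahydro-4H-chromene-4,5(6H)-dione
Product: 18 (2S)-7-hydroxy-2-{3-methoxy-5-(3-methylbut-2-en-1-yl)-4-[(triisopropylsilyl)oxy]phenyl}-2,3,7,8-tetrahydro-4H-chromene-4,5(6H)-dione (both C7 epimers)
Conditions: 48% aq. HF (5% v/v), MeCN, 0 °C to rt
Reagents that add atoms: none
Why: Acidic fluoride cleaves alkyl silyl ethers much faster than aryl silyl ethers, and the hindered aryl triisopropylsilyl ether is the least labile of all; the medium is too weakly acidic at this temperature to ionize C2–O1 or to hydrate the prenyl olefin.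

Step 12
Reactants: 18 (2S)-7-hydroxy-2-{3-methoxy-5-(3-methylbut-2-en-1-yl)-4-[(triisopropylsilyl)oxy]phenyl}-2,3,7,8-tetrahydro-4H-chromene-4,5(6H)-dione
Product: 20 (2S)-5,7-dihydroxy-2-{3-methoxy-5-(3-methylbut-2-en-1-yl)-4-[(triisopropylsilyl)oxy]phenyl}chroman-4-one, via 7-oxo trione 19 (not isolated)
Conditions: Dess–Martin periodinane (1.2 equiv), CH2Cl2, 0 °C
Reagents that add atoms: none
Why: Dess–Martin oxidation of the secondary carbinol gives trione 19, whose enolizations towards C6 and C8 produce the aromatic 5,7-dihydroxy ring; the chelated, acyl-deactivated ring A phenols are poor partners for the periodinane, the sensitive ring B phenol is still silylated, and C2 is untouched under these non-basic conditions.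

Step 13
Reactants: 20 (2S)-5,7-dihydroxy-2-{3-methoxy-5-(3-methylbut-2-en-1-yl)-4-[(triisopropylsilyl)oxy]phenyl}chroman-4-one
Product: 21 (2S)-5,7-dihydroxy-2-[4-hydroxy-3-methoxy-5-(3-methylbut-2-en-1-yl)phenyl]chroman-4-one
Conditions: Bu4NF, AcOH (1:1), THF, 0 °C
Reagents that add atoms: none
Why: Fluoride cleavage of the aryl silyl ether; acetic acid buffers the basicity of fluoride and phenoxide so that ring C is not opened to the chalcone and C2 keeps its configuration.

## Compound list

1 | vanillin | COc1cc(C=O)ccc1O | starting material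
2 | 3-chloro-3-methylbut-1-yne | CC(C)(Cl)C#C | starting material
3 | 3-methoxy-4-[(2-methylbut-3-yn-2-yl)oxy]benzaldehyde | COc1cc(C=O)ccc1OC(C)(C)C#C | intermediate
4 | 3-methoxy-4-[(2-methylbut-3-en-2-yl)oxy]benzaldehyde | COc1cc(C=O)ccc1OC(C)(C)C=C | intermediate
5 | 5-methoxy-3-(3-methylbut-2-en-1-yl)-4-oxocyclohexa-1,5-diene-1-carbaldehyde (racemic, not isolated) | O=CC1=CC(CC=C(C)C)C(=O)C(OC)=C1 | intermediate
6 | 4-hydroxy-3-methoxy-5-(3-methylbut-2-en-1-yl)benzaldehyde | COc1cc(C=O)cc(CC=C(C)C)c1O | intermediate
7 | 3-methoxy-5-(3-methylbut-2-en-1-yl)-4-[(triisopropylsilyl)oxy]benzaldehyde | COc1cc(C=O)cc(CC=C(C)C)c1O[Si](C(C)C)(C(C)C)C(C)C | intermediate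
8 | phloroglucinol | Oc1cc(O)cc(O)c1 | starting material
9 | 5-hydroxycyclohexane-1,3-dione | O=C1CC(=O)CC(O)C1 | intermediate
10 | 3,5-bis[(tert-butyldimethylsilyl)oxy]cyclohex-2-en-1-one (racemic, not isolated) | CC(C)(C)[Si](C)(C)OC1CC(=O)C=C(O[Si](C)(C)C(C)(C)C)C1 | intermediate
11 | 5-[(tert-butyldimethylsilyl)oxy]cyclohexane-1,3-dione | CC(C)(C)[Si](C)(C)OC1CC(=O)CC(=O)C1 | intermediate
12 | 5-[(tert-butyldimethylsilyl)oxy]-3-oxocyclohex-1-en-1-yl acetate (racemic, not isolated) | CC(=O)OC1=CC(=O)CC(O[Si](C)(C)C(C)(C)C)C1 | intermediate
13 | 2-acetyl-5-[(tert-butyldimethylsilyl)oxy]cyclohexane-1,3-dione, drawn as one of its rapidly exchanging enol tautomers | CC(=O)C1=C(O)CC(O[Si](C)(C)C(C)(C)C)CC1=O | intermediate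
14 | 2-acetyl-5-[(tert-butyldimethylsilyl)oxy]-3-methoxycyclohex-2-en-1-one (racemic) | CC(=O)C1=C(OC)CC(O[Si](C)(C)C(C)(C)C)CC1=O | intermediate
15 | 5-[(tert-butyldimethylsilyl)oxy]-3-methoxy-2-[1-(trimethylsilyloxy)ethenyl]cyclohex-2-en-1-one (racemic) | C=C(O[Si](C)(C)C)C1=C(OC)CC(O[Si](C)(C)C(C)(C)C)CC1=O | intermediate
16 | 5-[(tert-butyldimethylsilyl)oxy]-3-methoxy-2-[(3S)-3-{3-methoxy-5-(3-methylbut-2-en-1-yl)-4-[(triisopropylsilyl)oxy]phenyl}-3-(trimethylsilyloxy)propanoyl]cyclohex-2-en-1-one (both ring epimers, not isolated) | COc1cc([C@@H](O[Si](C)(C)C)CC(=O)C2=C(OC)CC(O[Si](C)(C)C(C)(C)C)CC2=O)cc(CC=C(C)C)c1O[Si](C(C)C)(C(C)C)C(C)C | intermediate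
17 | (2S)-7-[(tert-butyldimethylsilyl)oxy]-2-{3-methoxy-5-(3-methylbut-2-en-1-yl)-4-[(triisopropylsilyl)oxy]phenyl}-2,3,7,8-tetrahydro-4H-chromene-4,5(6H)-dione (both C7 epimers) | COc1cc([C@@H]2CC(=O)C3=C(CC(O[Si](C)(C)C(C)(C)C)CC3=O)O2)cc(CC=C(C)C)c1O[Si](C(C)C)(C(C)C)C(C)C | intermediate
18 | (2S)-7-hydroxy-2-{3-methoxy-5-(3-methylbut-2-en-1-yl)-4-[(triisopropylsilyl)oxy]phenyl}-2,3,7,8-tetrahydro-4H-chromene-4,5(6H)-dione (both C7 epimers) | COc1cc([C@@H]2CC(=O)C3=C(CC(O)CC3=O)O2)cc(CC=C(C)C)c1O[Si](C(C)C)(C(C)C)C(C)C | intermediate
19 | (2S)-2-{3-methoxy-5-(3-methylbut-2-en-1-yl)-4-[(triisopropylsilyl)oxy]phenyl}-2,3-dihydro-4H-chromene-4,5,7(6H,8H)-trione (not isolated) | COc1cc([C@@H]2CC(=O)C3=C(CC(=O)CC3=O)O2)cc(CC=C(C)C)c1O[Si](C(C)C)(C(C)C)C(C)C | intermediate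
20 | (2S)-5,7-dihydroxy-2-{3-methoxy-5-(3-methylbut-2-en-1-yl)-4-[(triisopropylsilyl)oxy]phenyl}chroman-4-one | COc1cc([C@@H]2CC(=O)c3c(O)cc(O)cc3O2)cc(CC=C(C)C)c1O[Si](C(C)C)(C(C)C)C(C)C | intermediate
21 | (2S)-5,7-dihydroxy-2-[4-hydroxy-3-methoxy-5-(3-methylbut-2-en-1-yl)phenyl]chroman-4-one | COc1cc([C@@H]2CC(=O)c3c(O)cc(O)cc3O2)cc(CC=C(C)C)c1O | target

## Step count and risks

Total: 13 steps. Longest linear sequence: 9 steps (8 to 21, steps 5 to 13). The aldehyde branch (1 to 7) has 4 steps.

Step 10 (key step). The enol silane of 15 is twisted and carries an electron-withdrawing ring carbonyl, and aldehyde 7 is electron-rich. Addition under a mild titanium Lewis acid may therefore be slow, facial selectivity may be modest, and the acid stage may erode configuration by ionizing the benzylic C2–O1 bond. Fallback, setting out from 14 and 7 and returning at 17: ketone 14 is enolized with Ipc2BCl (chlorodiisopinocampheylborane; one antipode, chosen for the 3S adduct) and Et3N. The boron enolate is added to 7 to give 5-[(tert-butyldimethylsilyl)oxy]-2-[(3S)-3-hydroxy-3-{3-methoxy-5-(3-methylbut-2-en-1-yl)-4-[(triisopropylsilyl)oxy]phenyl}propanoyl]-3-methoxycyclohex-2-en-1-one F1. This is enriched by crystallization or chromatography and closed to 17 with pyridinium p-toluenesulfonate in CH2Cl2. Here the chirality comes from a stoichiometric boron reagent and no silyl diene or strong acid is needed.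

Step 9. Deprotonation may occur at the ring CH2 groups in place of the acetyl methyl, followed by loss of the C5 silanolate and aromatization. Fallback, setting out from 14 and returning at 18:
- Aqueous HF in MeCN frees the carbinol to give 2-acetyl-5-hydroxy-3-methoxycyclohex-2-en-1-one F2.
- Two equivalents of LiN(iPr)2 form the alkoxide first; it cannot leave and it disfavours deprotonation at the flanking ring positions. TMSCl then gives 3-methoxy-5-(trimethylsilyloxy)-2-[1-(trimethylsilyloxy)ethenyl]cyclohex-2-en-1-one F3.
- F3 and 7 react under the conditions of step 10 through the bis(trimethylsilyl) aldol adduct F4. The acid stage also removes the C7 trimethylsilyl ether, so 18 is reached directly.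

Step 8. Methylation may take place at the side-chain enol oxygen or at carbon. Fallback, setting out from 13 and returning at 14: oxalyl chloride (cat. DMF, CH2Cl2) converts the ring enol into the vinylogous acid chloride 2-acetyl-5-[(tert-butyldimethylsilyl)oxy]-3-chlorocyclohex-2-en-1-one F5. Methanol and Et3N at 0 °C then replace chloride by addition–elimination at the ring carbon, which fixes the position of the methoxy group.

Step 11. The liberated β-hydroxy ketone may dehydrate under acid, which would cost the C7 oxygen on aromatization, and the aryl silyl ether may be partly lost. Fallback, setting out from 17 and returning at 21: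
- Bu4NF buffered with AcOH removes both silyl groups to give (2S)-7-hydroxy-2-[4-hydroxy-3-methoxy-5-(3-methylbut-2-en-1-yl)phenyl]-2,3,7,8-tetrahydro-4H-chromene-4,5(6H)-dione F6.
- A Pfitzner–Moffatt oxidation (DCC, DMSO, pyridinium trifluoroacetate, about one equivalent) then oxidizes the carbinol to (2S)-2-[4-hydroxy-3-methoxy-5-(3-methylbut-2-en-1-yl)phenyl]-2,3-dihydro-4H-chromene-4,5,7(6H,8H)-trione F7, which tautomerizes to 21.
- Activated DMSO does not oxidize phenols, and both ortho positions of the ring B phenol are occupied, so the usual ortho-thiomethylation has no site there.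

Step 5. Reduction may run past the dione stage, and the water-soluble product may be hard to isolate. Fallback, setting out from 8 and returning at 11: exhaustive hydrogenation (H2, Rh/Al2O3, EtOH) gives all-cis-cyclohexane-1,3,5-triol F8. Statistical mono-silylation (TBSCl, imidazole; the three hydroxyls are equivalent) gives all-cis-5-[(tert-butyldimethylsilyl)oxy]cyclohexane-1,3-diol F9. Double oxidation with Dess–Martin periodinane gives 11.

## Further compounds

F1 | step 10 | 5-[(tert-butyldimethylsilyl)oxy]-2-[(3S)-3-hydroxy-3-{3-methoxy-5-(3-methylbut-2-en-1-yl)-4-[(triisopropylsilyl)oxy]phenyl}propanoyl]-3-methoxycyclohex-2-en-1-one | COc1cc([C@@H](O)CC(=O)C2=C(OC)CC(O[Si](C)(C)C(C)(C)C)CC2=O)cc(CC=C(C)C)c1O[Si](C(C)C)(C(C)C)C(C)C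
F2 | step 9 | 2-acetyl-5-hydroxy-3-methoxycyclohex-2-en-1-one (racemic) | CC(=O)C1=C(OC)CC(O)CC1=O
F3 | step 9 | 3-methoxy-5-(trimethylsilyloxy)-2-[1-(trimethylsilyloxy)ethenyl]cyclohex-2-en-1-one (racemic) | C=C(O[Si](C)(C)C)C1=C(OC)CC(O[Si](C)(C)C)CC1=O
F4 | step 9 | 3-methoxy-2-[(3S)-3-{3-methoxy-5-(3-methylbut-2-en-1-yl)-4-[(triisopropylsilyl)oxy]phenyl}-3-(trimethylsilyloxy)propanoyl]-5-(trimethylsilyloxy)cyclohex-2-en-1-one | COc1cc([C@@H](O[Si](C)(C)C)CC(=O)C2=C(OC)CC(O[Si](C)(C)C)CC2=O)cc(CC=C(C)C)c1O[Si](C(C)C)(C(C)C)C(C)C
F5 | step 8 | 2-acetyl-5-[(tert-butyldimethylsilyl)oxy]-3-chlorocyclohex-2-en-1-one (racemic) | CC(=O)C1=C(Cl)CC(O[Si](C)(C)C(C)(C)C)CC1=O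
F6 | step 11 | (2S)-7-hydroxy-2-[4-hydroxy-3-methoxy-5-(3-methylbut-2-en-1-yl)phenyl]-2,3,7,8-tetrahydro-4H-chromene-4,5(6H)-dione | COc1cc([C@@H]2CC(=O)C3=C(CC(O)CC3=O)O2)cc(CC=C(C)C)c1O
F7 | step 11 | (2S)-2-[4-hydroxy-3-methoxy-5-(3-methylbut-2-en-1-yl)phenyl]-2,3-dihydro-4H-chromene-4,5,7(6H,8H)-trione | COc1cc([C@@H]2CC(=O)C3=C(CC(=O)CC3=O)O2)cc(CC=C(C)C)c1O
F8 | step 5 | all-cis-cyclohexane-1,3,5-triol | O[C@@H]1C[C@H](O)C[C@H](O)C1
F9 | step 5 | all-cis-5-[(tert-butyldimethylsilyl)oxy]cyclohexane-1,3-diol | CC(C)(C)[Si](C)(C)O[C@@H]1C[C@H](O)C[C@H](O)C1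
A1 | alternative 1 | (3R)-3-[(tert-butyldimethylsilyl)oxy]-1-[2-hydroxy-4,6-bis(methoxymethoxy)phenyl]-3-[3-methoxy-4-(methoxymethoxy)-5-(3-methylbut-2-en-1-yl)phenyl]propan-1-one | COc1cc([C@H](O[Si](C)(C)C(C)(C)C)CC(=O)c2c(O)cc(OCOC)cc2OCOC)cc(CC=C(C)C)c1OCOC
A2 | alternative 1 | (3R)-3-[(tert-butyldimethylsilyl)oxy]-3-[3-methoxy-4-(methoxymethoxy)-5-(3-methylbut-2-en-1-yl)phenyl]propanoic acid | COc1cc([C@H](O[Si](C)(C)C(C)(C)C)CC(=O)O)cc(CC=C(C)C)c1OCOC
A3 | alternative 1 | 3,5-bis(methoxymethoxy)-2-(trimethylsilyl)phenyl trifluoromethanesulfonate | COCOc1cc(OCOC)cc(OS(=O)(=O)C(F)(F)F)c1[Si](C)(C)C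
A4 | alternative 2 | 5,7-bis(methoxymethoxy)-2-[3-methoxy-4-(methoxymethoxy)-5-(3-methylbut-2-en-1-yl)phenyl]-4H-chromen-4-one | COc1cc(-c2cc(=O)c3c(OCOC)cc(OCOC)cc3o2)cc(CC=C(C)C)c1OCOC
A5 | alternative 2 | 2-iodo-3,5-bis(methoxymethoxy)phenol | Oc1cc(OCOC)cc(OCOC)c1I
A6 | alternative 2 | 5-ethynyl-1-methoxy-2-(methoxymethoxy)-3-(3-methylbut-2-en-1-yl)benzene | COc1cc(C#C)cc(CC=C(C)C)c1OCOC
A7 | alternative 3 | (2S)-5,7-bis[(tert-butyldimethylsilyl)oxy]-2-{4-[(tert-butyldimethylsilyl)oxy]-3-methoxy-5-(3-methylbut-2-en-1-yl)phenyl}chroman-4-one | COc1cc([C@@H]2CC(=O)c3c(O[Si](C)(C)C(C)(C)C)cc(O[Si](C)(C)C(C)(C)C)cc3O2)cc(CC=C(C)C)c1O[Si](C)(C)C(C)(C)C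
A8 | alternative 3 | 5,7-bis[(tert-butyldimethylsilyl)oxy]-2-{4-[(tert-butyldimethylsilyl)oxy]-3-methoxy-5-(3-methylbut-2-en-1-yl)phenyl}-4-methylidene-4H-1,3-benzodioxine (racemic) | C=C1OC(c2cc(OC)c(O[Si](C)(C)C(C)(C)C)c(CC=C(C)C)c2)Oc2cc(O[Si](C)(C)C(C)(C)C)cc(O[Si](C)(C)C(C)(C)C)c12
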